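The numbers of this flask are made up.

If you are shown Q falling and X rising, the thing to reckon is how many live ends work, and for how long.

    Q + G → L + X (k1 = 0.0027 M⁻¹ s⁻¹)
    Q + L → X + L, rate k2*[L]*[Q] (k2 = 0.054 M⁻¹ s⁻¹)
    Q + G → Q.G (k3 = 0.0015 M⁻¹ s⁻¹)

Q 0.45 M; G 2.2 mM; time 1.0 h

- the average divides the monomer in chains by the number of chains begun, living and dead together
- run time (flask): 1.0 h

* average number of monomer units in a chain (chains begun, living or dead) at 1.0 h
* part of the Q that has reacted at 1.0 h

Solve this flask at both ends and join them. Early on, G leaves by two paths, so the share becoming L is the chain-starting constant over the sum of both constants, 64.3 %, and G decays with a mean life, one over that sum times the charge of Q, 0.147 h, which is also the delay by which the live ends lag, shorter than the run. Later, taking L as constant, Q decays pseudo-first-order, so c is one minus the exponential of minus the chain dose, and dp is the Q taken into chains per live end.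

Errors in the growth constant or the G charge enter that dose at full weight. The two G constants enter through the share at 35.7 % of their error, and their sum and the Q charge enter through the delay at 17.2 %, though dp carries the Q charge in full.

Now the numbers: 1.41 mM of live ends give 0.235 for the chain dose, the growth constant times the live ends times the time less the delay, hence c 20.9 % and dp 66.5. At this dose an error in the G charge reaches dp at 11.3 % of its size, since the live ends stand on both sides of the fraction.

The forecast, reasoning that “G is essentially used up within the first several minutes”, gave 67 and 21.2 %, its c slightly above yours. The flask gives dp 67.1 and c 21.2 %.

In the neighbouring flask, G is charged at 0.0013 M and the charge of Q is unchanged, so share and delay stay and the live ends fall to 0.836 mM. Its chain dose is 0.139, which reckons to c 13.0 % and dp 69.7. That neighbouring flask gives c 13.2 % and dp 70.5, with L at 8.34 × 10⁻⁴ M.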